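**Retrosynthetic overview**

1. Target acid ⇐ its methyl ester ⇐ aryl allyl ether by a formal [1,3] O→C allyl shift to the free ortho carbon ⇐ (E)-allylic C20 alcohol + methyl 4-hydroxybenzoate, joined through the O–C15 bond.
2. (E)-Allylic alcohol ⇐ E-enoate ⇐ bicyclic C18 methyl ketone (the olefination sets 13E).
3. Δ8(9) ketone ⇐ tricyclic enol ether (mirror image of sclareol oxide) by acid opening of its C8–O bond.
4. Enol ether ⇐ (5E,9E)-farnesylacetone by a catalytic asymmetric cyclization that ends with C8–O bond formation and sets 5R,10R (labdane numbering; 4aR,8aR of the octahydronaphthalene). This is the mirror-image series of sclareol, so the chiral pool is not used.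
5. Ring order: carbocyclic rings A and B plus a temporary pyran ring C in one step; ring C is then opened; the benzene ring is bought.

Assumptions: (5E,9E)-farnesylacetone is bought as the single geometric isomer; the enantiomer of the acid catalyst that gives the 5R,10R series is chosen by trial (sign of rotation checked against material made from natural sclareol, which is 5S,10S).

**Step 1**
Reactants: 1 (5E,9E)-farnesylacetone, (5E,9E)-6,10,14-trimethylpentadeca-5,9,13-trien-2-one
Product: 2 ent-sclareol oxide, (4aS,6aR,10aR,10bS)-3,4a,7,7,10a-pentamethyl-4a,5,6,6a,7,8,9,10,10a,10b-decahydro-1H-benzo[f]chromene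
Conditions: C2-symmetric HN[P(=NSO2CF3)(O2C20H10Ar2)]2 (Ar = 3,5-(CF3)2C6H3; O2C20H10Ar2 = 3,3′-diaryl-1,1′-binaphthalene-2,2′-diolate) 3 mol% (used as whichever enantiomer delivers the 5R,10R product), (CF3)3COH, 0 °C
Reagents that add atoms: none
Why: Proposed new method: the confined chiral acid protonates the terminal trisubstituted olefin of 1 while the chain is folded chair–chair in its pocket, the two E-olefins add anti (Stork–Eschenmoser course) so that C5–H and C10–CH3 end up trans, and the ketone oxygen captures the C8 cation through a six-membered ring before the counter-anion removes H-12, so the catalyst fixes the absolute sense (5R,10R) at the first ring closure and the E,E-geometry fixes the rest; the closest known reaction types are the imidodiphosphorimidate-catalysed, alcohol-terminated cyclization of homofarnesol to ambroxide in fluorinated alcohols and the racemic superacid cyclization of farnesylacetone to sclareol oxide, the new element being an enantioselective version with a ketone as the terminating nucleophile.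

**Step 2**
Reactants: 2 ent-sclareol oxide
Product: 3 4-[(4aR,8aR)-2,5,5,8a-tetramethyl-3,4,4a,5,6,7,8,8a-octahydronaphthalen-1-yl]butan-2-one
Conditions: p-TsOH·H2O (10 mol%), toluene, 80 °C; minor ring-olefin isomers removed on AgNO3–SiO2
Reagents that add atoms: none
Why: Acid-catalysed E1 ring-opening of the cyclic enol ether (protonation at C-12, heterolysis of the tertiary C8–O bond, loss of H-9) under thermodynamic control is expected to favour the tetrasubstituted Δ8(9) olefin and frees the methyl ketone; the C8 and C9 centres are erased and 4aR,8aR are untouched.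

**Step 3**
Reactants: 3 the Δ8(9) methyl ketone
Product: 4 ethyl (2E)-3-methyl-5-[(4aR,8aR)-2,5,5,8a-tetramethyl-3,4,4a,5,6,7,8,8a-octahydronaphthalen-1-yl]pent-2-enoate
Conditions: (EtO)2P(O)CH2CO2Et, NaH, THF, 0 °C to reflux; Z isomer removed by chromatography
Reagents that add atoms: triethyl phosphonoacetate, CCOC(=O)CP(=O)(OCC)OCC
Why: Horner–Wadsworth–Emmons olefination of the unhindered methyl ketone gives the conjugated ester mainly as the E isomer (typically about 5:1), and removing the minor Z isomer fixes the 13E geometry.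

**Step 4**
Reactants: 4 the E-enoate
Product: 5 (2E)-3-methyl-5-[(4aR,8aR)-2,5,5,8a-tetramethyl-3,4,4a,5,6,7,8,8a-octahydronaphthalen-1-yl]pent-2-en-1-ol
Conditions: i-Bu2AlH (2.5 equiv), CH2Cl2, −78 °C; aqueous KNaC4H4O6 work-up
Reagents that add atoms: none
Why: 1,2-Reduction of the conjugated ester by the aluminium hydride at low temperature gives the allylic alcohol without touching either olefin or the olefin geometry.

**Step 5**
Reactants: 5 the (E)-allylic alcohol; 6 methyl 4-hydroxybenzoate
Product: 7 methyl 4-{[(2E)-3-methyl-5-[(4aR,8aR)-2,5,5,8a-tetramethyl-3,4,4a,5,6,7,8,8a-octahydronaphthalen-1-yl]pent-2-en-1-yl]oxy}benzoate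
Conditions: PPh3, DIAD, THF, 0 °C to rt
Reagents that add atoms: none
Why: Mitsunobu etherification: the acidic phenol (pKa about 8.4) is alkylated on oxygen by the activated primary allylic alcohol in SN2 fashion, forming the O–C15 bond that joins the two halves with the E-olefin intact.

**Step 6**
Reactants: 7 the aryl allyl ether
Product: 8 methyl 4-hydroxy-3-[(2E)-3-methyl-5-[(4aR,8aR)-2,5,5,8a-tetramethyl-3,4,4a,5,6,7,8,8a-octahydronaphthalen-1-yl]pent-2-en-1-yl]benzoate
Conditions: MgSiO3 (Florisil-grade activated magnesium silicate), toluene, 100 °C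
Reagents that add atoms: none
Why: Formal [1,3] O-to-C allyl shift on the weakly acidic silicate surface (contact allyl cation/phenoxide pair recombining at the ortho carbon, para being blocked by the ester), a known reaction type for aryl prenyl-type ethers that keeps the linear attachment and the E-olefin.

**Step 7**
Reactants: 8 the phenol methyl ester
Product: 10 4-hydroxy-3-[(2E)-3-methyl-5-[(4aR,8aR)-2,5,5,8a-tetramethyl-3,4,4a,5,6,7,8,8a-octahydronaphthalen-1-yl]pent-2-en-1-yl]benzoic acid (target), via dilithium phenoxide-carboxylate 9 (not isolated)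
Conditions: LiOH·H2O (6 equiv), THF/MeOH/H2O, 65 °C; then 1 M HCl to pH 3, 0 °C
Reagents that add atoms: lithium hydroxide, [Li+].[OH-]
Why: Saponification of the methyl ester (BAc2) followed by brief cold acidification gives the acid; base leaves the skipped olefins alone and the cold, short acid contact avoids chroman formation.

**Compound list**

1 | (5E,9E)-farnesylacetone | CC(=O)CC/C=C(\C)CC/C=C(\C)CCC=C(C)C | starting material
2 | ent-sclareol oxide, (4aS,6aR,10aR,10bS)-3,4a,7,7,10a-pentamethyl-decahydro-1H-benzo[f]chromene | CC1=CC[C@H]2[C@]3(C)CCCC(C)(C)[C@H]3CC[C@]2(C)O1 | intermediate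
3 | 4-[(4aR,8aR)-2,5,5,8a-tetramethyl-3,4,4a,5,6,7,8,8a-octahydronaphthalen-1-yl]butan-2-one | CC1=C(CCC(C)=O)[C@]2(C)CCCC(C)(C)[C@H]2CC1 | intermediate
4 | ethyl (2E)-3-methyl-5-[(4aR,8aR)-2,5,5,8a-tetramethyl-octahydronaphthalen-1-yl]pent-2-enoate | CC1=C(CC/C(C)=C/C(=O)OCC)[C@]2(C)CCCC(C)(C)[C@H]2CC1 | intermediate
5 | (2E)-3-methyl-5-[(4aR,8aR)-2,5,5,8a-tetramethyl-octahydronaphthalen-1-yl]pent-2-en-1-ol | CC1=C(CC/C(C)=C/CO)[C@]2(C)CCCC(C)(C)[C@H]2CC1 | intermediate
6 | methyl 4-hydroxybenzoate | COC(=O)c1ccc(O)cc1 | starting material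
7 | methyl 4-{[(2E)-3-methyl-5-[(4aR,8aR)-2,5,5,8a-tetramethyl-octahydronaphthalen-1-yl]pent-2-en-1-yl]oxy}benzoate | CC1=C(CC/C(C)=C/COc3ccc(cc3)C(=O)OC)[C@]2(C)CCCC(C)(C)[C@H]2CC1 | intermediate
8 | methyl 4-hydroxy-3-[(2E)-3-methyl-5-[(4aR,8aR)-2,5,5,8a-tetramethyl-octahydronaphthalen-1-yl]pent-2-en-1-yl]benzoate | CC1=C(CC/C(C)=C/Cc2cc(C(=O)OC)ccc2O)[C@]2(C)CCCC(C)(C)[C@H]2CC1 | intermediate
9 | dilithium salt (phenoxide and carboxylate) of the target | [Li+].[Li+].CC1=C(CC/C(C)=C/Cc2cc(C(=O)[O-])ccc2[O-])[C@]2(C)CCCC(C)(C)[C@H]2CC1 | intermediate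
10 | 4-hydroxy-3-[(2E)-3-methyl-5-[(4aR,8aR)-2,5,5,8a-tetramethyl-3,4,4a,5,6,7,8,8a-octahydronaphthalen-1-yl]pent-2-en-1-yl]benzoic acid | CC1=C(CC/C(C)=C/Cc2cc(C(=O)O)ccc2O)[C@]2(C)CCCC(C)(C)[C@H]2CC1 | target

**Step count and risks**

Total steps: 7. Longest linear sequence: 7 (from 1).

Steps most likely to fail:

Step 1 (the proposed new method). The ketone is more basic than the olefins and may bind the acid, lowering turnover or enantioselectivity. Fallback with known chemistry: starting again from 1, ClSO3H in 2-nitropropane at −78 °C closes the same tricycle without enantiocontrol to give racemic sclareol oxide F1, which is opened with p-TsOH in toluene as in step 2 to racemic ketone F2. F2 is resolved by preparative supercritical-fluid chromatography on an amylose tris(3,5-dimethylphenylcarbamate) phase. The (4aR,8aR)-enantiomer is compound 3, where the route is rejoined.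

Step 2. The C8 cation may re-close onto the ketone, may give too much Δ7 or exocyclic olefin, or may be C-alkylated by the ketone enol. Fallback: setting out from 2, the enol ether is hydrolysed instead (1 M aqueous HCl, THF, rt; the C8–O bond stays intact) to hydroxy ketone F3. F3 is olefinated as in step 3 (triethyl phosphonoacetate, NaH, THF) to hydroxy ester F4. With the ketone gone, the C8 cation can no longer re-close, so dehydration of F4 under equilibrating conditions (p-TsOH, toluene, 90 °C, water removal) gives the Δ8(9) ester, compound 4, where the route is rejoined.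

Step 6. The ion pair may escape, the product may cyclise to a chroman, or the deactivated ortho carbon may react too slowly. Fallback: setting out from 5, PBr3 (Et2O, −10 °C) gives allylic bromide F5. The sodium salt of 6 (NaH, toluene, rt, heterogeneous) is then alkylated at the ortho carbon by F5, a classical ortho-allylation of phenoxides in non-polar medium that retains the E-olefin. This gives compound 8 directly, where the route is rejoined; the O-alkylated by-product is 7 and can be recycled.

**Further compounds**

F1 | step 1 | racemic sclareol oxide (1:1 mixture of 2 and its mirror image) | CC1=CC[C@H]2[C@]3(C)CCCC(C)(C)[C@H]3CC[C@]2(C)O1.CC1=CC[C@@H]2[C@@]3(C)CCCC(C)(C)[C@@H]3CC[C@@]2(C)O1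
F2 | step 1 | racemic 4-(2,5,5,8a-tetramethyl-3,4,4a,5,6,7,8,8a-octahydronaphthalen-1-yl)butan-2-one (1:1 mixture of 3 and its mirror image) | CC1=C(CCC(C)=O)[C@]2(C)CCCC(C)(C)[C@H]2CC1.CC1=C(CCC(C)=O)[C@@]2(C)CCCC(C)(C)[C@@H]2CC1
F3 | step 2 | 4-[(1S,2S,4aR,8aR)-2-hydroxy-2,5,5,8a-tetramethyldecahydronaphthalen-1-yl]butan-2-one | CC(=O)CC[C@H]1[C@]2(C)CCCC(C)(C)[C@H]2CC[C@]1(C)O
F4 | step 2 | ethyl (2E)-5-[(1S,2S,4aR,8aR)-2-hydroxy-2,5,5,8a-tetramethyldecahydronaphthalen-1-yl]-3-methylpent-2-enoate | CCOC(=O)/C=C(\C)CC[C@H]1[C@]2(C)CCCC(C)(C)[C@H]2CC[C@]1(C)O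
F5 | step 6 | (4aR,8aR)-1-[(3E)-5-bromo-3-methylpent-3-en-1-yl]-2,5,5,8a-tetramethyl-3,4,4a,5,6,7,8,8a-octahydronaphthalene | CC1=C(CC/C(C)=C/CBr)[C@]2(C)CCCC(C)(C)[C@H]2CC1
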